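**Assumption (one line):** (+)-α-pinene of high enantiomeric purity is used, because its ee passes unchanged into C1; allyl hydrogen malonate (32) is taken as purchasable (otherwise one operation from Meldrum's acid and allyl alcohol).

## Analysis of the target

Atom numbering: carbocycle C1 (CH bearing C15), C2 (CH2), C3 (OCH), C4 (CH bearing C18H2O), C5, C6, C7 (=CH), C8 (bears CHO), C9, C10, C11 (=CH), C12 (bears CH3), C13, C14; C15 is the quaternary carbon with two methyl groups, bonded to the oxygen that bridges to C3.

- The target is a 14-membered carbocycle (C1–C14) bridged between C1 and C3 by O–C15(CH3)2. The atoms O, C15, C1, C2 and C3 form a 2,2-dimethyloxolane inside a 14-oxabicyclo[11.2.1]hexadecane frame.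
- There are three stereocentres, C1, C3 and C4, all R. C1 and C3 are cis on the oxolane, and C4, outside the oxolane but next to C3, carries C18.
- Two trisubstituted alkenes must be made with defined geometry: Z-C11=C12 (methyl on C12) and E-C7=C8 (formyl on C8).
- The sensitive groups are the malonic half ester (decarboxylation, acidic CH2 and CO2H), the enal (conjugate addition, condensation, possible oxa-Michael attack by a free C18 hydroxyl on C7) and the Z-alkene (acid).
- The hard points are the hindered tertiary C15–O bond next to C1, the C3/C4 pair that has to be related to a remote C1, and closure of the macrocycle.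
- The strategy rests on one feature. C15 is flanked by C1, and C1 sends out two two-carbon arms, C2–C3 and C14–C13. Removing the oxygen between C15 and C3 leaves a 2,2-dimethylcyclobutane, which is the four-membered ring of α-pinene (pinene C6 = C15, C5 = C1, C7 = C2, C1 = C3, C4 = C14, C3 = C13).

## Retrosynthetic reasoning

**C18–O acyl bond (34 ⇒ 33 ⇒ 31 + 32).** The malonic half ester is the most fragile group and is disconnected last. 33 holds it as the allyl ester, and 31 is the hydroxy enal. Forward, the only free hydroxyl is acylated and the allyl group is removed under neutral conditions.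

**Oxidation levels at C8 and C4 (31 ⇒ 30 ⇒ 29).** The formyl carbon on C8 and C18 are both traced to esters in 29. One hydride reduction then gives diol 30, and the allylic/saturated difference distinguishes the two alcohols, so C18 never needs a protecting group.

**C7=C8 (29 ⇒ 28).** The carbocycle is opened at the enoate. This site is chosen because olefination of an unhindered aldehyde (C7) by a phosphonate carbanion (C8) is E-selective by nature and lies far from the stereocentres. Opening at C11=C12 would need Z control in the ring-forming step, and opening at C3–C4 would make ring closure responsible for two stereocentres. Forward, the step needs high dilution and a mild base.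

**C8–C9 (28 ⇒ 27 ⇒ 25 + 26).** C8, its ester and the phosphorus come from 26 by alkylation with the primary homoallylic iodide 25. The C7 aldehyde stays masked as the dimethyl acetal until the phosphonate is in place.

**C9 activation (25 ⇒ 24 ⇒ 23).** These are functional-group changes only: silyl ether to alcohol to iodide.

**O–C3 and C4–C18 (23 ⇒ 22).** Both bonds are cut together, back to the E-alkenol 22. The ring is reopened here on purpose: a carbon nucleophile adding to a C3 oxocarbenium ion of the intact oxolane would be expected to enter trans to the C1 arm, whereas ring closure onto the alkene can place both arms pseudo-equatorial (cis). Forward, the step must be 5-exo, anti across the alkene and followed by carbonylation with retention, so that alkene geometry becomes the C4 configuration.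

**C3=C4 (22 ⇒ 17 + 21).** Anti addition gives the target's C3/C4 relationship only from the E-alkene. A Wittig reaction of lactol 17 would give the Z-alkene and hence the C4 epimer, so an E-selective sulfone olefination is used. Sulfone 21 brings C4–C7 (four carbons) with C7 at the aldehyde oxidation level.

**C12–C13 (17 ⇒ 16 ⇒ 8 + 14).** The sp3–sp2 bond is cut so that the Z-alkene is made beforehand in 14 and transferred with retention. Iodide 14 has to hold C9–C12 and the methyl group, five carbons, because C9 must later be the alkylating carbon for C8.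

**Side fragments (14 ⇒ 11 + 12, 11 ⇒ 10 ⇒ 9; 21 ⇒ 20 ⇒ 18 + 19).** The Z-iodoalkene comes from an α-iodo-ylide olefination of a three-carbon aldehyde. The sulfone comes from S-alkylation and oxidation.

**C13 activation (8 ⇒ 7 ⇒ 6).** The free acid arm of 6 is reduced in the presence of the lactone. This is possible because the two arms of C1 emerge from the key step at different oxidation patterns (acid and lactone).

**C15–O (6 ⇒ 5).** The tertiary ether bond is traced to oxygen insertion into the C15–C3 bond of cyclobutanone 5. The hindered C–O bond is thus never made by substitution or addition, and C1 is already in place.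

**Cyclobutanone (5 ⇒ 4 ⇒ 3 ⇒ 2 ⇒ 1).** The keto acid is the degradation product of 1. Alkene cleavage gives both arms, and the acetyl group is removed by a second oxygen insertion, hydrolysis and oxidation.

## Alternatives that were turned down

**Alternative 1:** The C3–C4 bond is taken as the ring-closing bond of the carbocycle, with the oxolane left open.
- Forward key step: a Lewis acid (BF3·OEt2) activates a C3 aldehyde, and a tethered, enantioenriched α-alkoxyallyl stannane adds through its γ-carbon (C4), anti to tin. This gives the macrocyclic syn alcohol A1 with a Z-enol ether on C4.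
- For it: one step closes the 14-membered ring and sets C3 and C4 under reagent control, independently of C1.
- Against it: in A1 the enol ether has two carbons, so one must be excised oxidatively in the presence of two trisubstituted alkenes to reach C18. The oxolane must then be closed between the C3 hydroxyl and C15 with retention at C3, which means ionising the tertiary C15 centre. The C11=C12 alkene is placed to trap that cation in a five- or six-membered cation–olefin cyclisation. The route also needs stoichiometric tin, an asymmetric acylstannane reduction and a long linear precursor.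
- Comparison: this alternative is stronger on C3/C4 control and on convergence. The chosen strategy offers instead the ready-made C15–O bond and C1 stereocentre, and avoids late tertiary ether formation.

**Alternative 2:** The C2–C3 and C1–C15 bonds of the oxolane are cut, back to an aldehyde (C3 with C4 attached) and an allylic 1,2-diol joined as a dioxolane.
- Forward key step: SnCl4 opens the acetal to an oxocarbenium ion at C3, the alkene terminus C2 adds (Prins), and the cation at C1 triggers a pinacol shift of C15 from C14 to C1. The product is the cis-3-formyloxolane A2.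
- For it: two C–C bonds form, the ring closes once and is never reopened, and the cis C1/C3 relationship is fixed by a chair-like transition state. On ring stereocontrol it is stronger than the chosen route.
- Against it: in A2, C14 emerges as a formyl group on the epimerisable C1, although the target needs C14 as a methylene bonded to C13. That requires olefination and a selective alkene reduction, or a coupling at a β-branched sp3 carbon. The aldehyde partner carries C4 α to its carbonyl and must survive acetalisation and a strong Lewis acid without epimerising. Both components must be made enantiopure.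
- Comparison: the chosen strategy offers instead both arms of C1 at the right length and oxidation level, and absolute configuration without any asymmetric step.

**Alternative 3:** The O–C3 and C4–C18 bonds are cut together, back to an acyclic E-alkenol with a tertiary C15 hydroxyl.
- Forward key step: PdCl2 with CuCl2 under CO in methanol; anti oxypalladation then carbonylation gives A3.
- For it: one step closes the ring, sets C3 and C4 and installs C18. Its alkenol could be built by an auxiliary-controlled allylation with an E-allylic electrophile and methyl addition to an ester. That gives a more secure alkene geometry and probably a shorter path than the lactol olefination used here, so on these points it is as strong or stronger.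
- Against it: C1 needs an auxiliary or a catalyst, and the cis C1/C3 outcome rests on the kinetic preference of the cyclisation.
- Comparison: the chosen route uses the same cyclisation as step 16 and shares that risk. It adds a terpene source for C1 and for the tertiary C15–O bond, with the two arms already differentiated. The cost is that the oxolane made in the key step is opened at the lactol stage and closed again.

Key step: step 5

## Route

Step 1
Reactants: 1 (+)-α-pinene
Product: 2 cis-pinonic acid, 2-[(1S,3S)-3-acetyl-2,2-dimethylcyclobutyl]acetic acid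
Conditions: RuCl3·xH2O (2 mol%), NaIO4 (4.1 equiv), CCl4/MeCN/H2O (2:2:3), rt
Reagents that add atoms: sodium periodate, [Na+].[O-]I(=O)(=O)=O
Why: RuO4 formed in situ cleaves the trisubstituted alkene to the methyl ketone and the carboxylic acid (oxidative alkene cleavage); neither cyclobutane stereocentre is touched, so the two ring substituents stay cis.

Step 2
Reactants: 2 cis-pinonic acid
Product: 3 2-[(1S,3S)-3-acetoxy-2,2-dimethylcyclobutyl]acetic acid
Conditions: mCPBA (2.5 equiv), CHCl3, 45 °C, dark
Reagents that add atoms: m-chloroperbenzoic acid, O=C(OO)c1cccc(Cl)c1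
Why: Baeyer–Villiger oxidation of a methyl ketone; the secondary cyclobutyl carbon migrates in preference to methyl and with retention, so the acetoxy group takes the place of the acetyl group.

Step 3
Reactants: 3 acetoxy acid
Product: 4 2-[(1S,3S)-3-hydroxy-2,2-dimethylcyclobutyl]acetic acid
Conditions: NaOH (3 equiv), MeOH/H2O, rt; then cold 1 M HCl to pH 2, EtOAc extraction
Reagents that add atoms: none
Why: Saponification of the acetate by acyl–oxygen cleavage; the carbinol C–O bond is not broken, so the configuration is kept.

Step 4
Reactants: 4 hydroxy acid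
Product: 5 (S)-2-(2,2-dimethyl-3-oxocyclobutyl)acetic acid
Conditions: RuCl3·xH2O (2 mol%), NaIO4 (1.5 equiv), CCl4/MeCN/H2O, 0 °C to rt
Reagents that add atoms: none
Why: RuO4 oxidation of a secondary alcohol to the ketone; a two-electron oxidant is chosen because one-electron oxidants fragment cyclobutanols. The stereocentre lies β to the new carbonyl and cannot epimerise by enolisation.

Step 5
Reactants: 5 (S)-2-(2,2-dimethyl-3-oxocyclobutyl)acetic acid
Product: 6 (R)-terpenylic acid, 2-[(3R)-2,2-dimethyl-5-oxooxolan-3-yl]acetic acid
Conditions: mCPBA (1.3 equiv), CH2Cl2, 0 °C to rt; m-chlorobenzoic acid removed by trituration with cold water, product extracted from the filtrate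
Reagents that add atoms: m-chloroperbenzoic acid, O=C(OO)c1cccc(Cl)c1
Why: The peracid adds to the strained carbonyl C3 to give the tetrahedral Criegee adduct, and relief of cyclobutanone strain makes this addition fast. A 1,2-shift then moves C15 from C3 to the proximal peroxide oxygen as m-chlorobenzoate leaves, which creates the C15–O bond. The closest known reaction type is the Baeyer–Villiger ring expansion of 2,2-disubstituted cyclobutanones to 5,5-disubstituted γ-butyrolactones. The oxolane (as its 2-one) is closed by one-atom expansion of the four-membered ring, not by an end-to-end cyclisation, so no ring-closure rule or entropic penalty applies. No stereocentre is created: C15 is not stereogenic and migrates with retention, and C1 is β to the carbonyl and outside the migrating bonds, so the R configuration taken from (1R,5R)-α-pinene is carried through. The selectivity needed is regiochemical, migration of quaternary C15 and not of the C2 methylene. It is secured by the substitution pattern, since the fully substituted carbon carries positive charge in the migration transition state far better than the methylene. The acid arm is a spectator and leaves C13 and C3 as chemically distinct handles.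

Step 6
Reactants: 6 (R)-terpenylic acid
Product: 7 (4R)-4-(2-hydroxyethyl)-5,5-dimethyloxolan-2-one
Conditions: BH3·THF (1.3 equiv), THF, −10 °C to rt; MeOH quench
Reagents that add atoms: none
Why: Borane reduces the carboxylic acid through its acyloxyborane much faster than the γ-lactone (chemoselective acid reduction). A neutral work-up avoids translactonisation to the δ-lactone, which the gem-dimethyl effect disfavours anyway.

Step 7
Reactants: 7 hydroxyethyl lactone
Product: 8 (4S)-4-(2-iodoethyl)-5,5-dimethyloxolan-2-one
Conditions: PPh3 (1.3 equiv), I2 (1.3 equiv), imidazole (1.5 equiv), CH2Cl2, 0 °C to rt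
Reagents that add atoms: iodine, II
Why: Appel-type iodination of a primary alcohol through the alkoxyphosphonium iodide (SN2 at C13); the descriptor changes only because iodine raises the CIP rank of the side chain.

Step 8
Reactants: 9 propane-1,3-diol
Product: 10 3-[(tert-butyldiphenylsilyl)oxy]propan-1-ol
Conditions: 9 (3 equiv), TBDPSCl (1 equiv), imidazole (1.2 equiv), THF, 0 °C to rt
Reagents that add atoms: tert-butyl(chloro)diphenylsilane, CC(C)(C)[Si](Cl)(c1ccccc1)c1ccccc1
Why: Monosilylation of a symmetrical diol used in excess; the TBDPS ether is chosen because it must survive base, hydride and the mildly acidic carbonylation medium.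

Step 9
Reactants: 10 monosilyl ether
Product: 11 3-[(tert-butyldiphenylsilyl)oxy]propanal
Conditions: TEMPO (10 mol%), PhI(OAc)2 (1.1 equiv), CH2Cl2, rt
Reagents that add atoms: none
Why: Oxoammonium-mediated oxidation of a primary alcohol stops at the aldehyde; the non-basic medium avoids β-elimination of the silyloxy group.

Step 10
Reactants: 11 3-[(tert-butyldiphenylsilyl)oxy]propanal; 12 ethyltriphenylphosphonium iodide
Product: 14 (Z)-tert-butyl[(4-iodopent-3-en-1-yl)oxy]diphenylsilane, via (1-iodoethyl)triphenylphosphonium iodide 13 (not isolated)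
Conditions: 12, n-BuLi, THF, rt; I2, −78 °C; NaN(SiMe3)2, −20 °C; then 11, −78 to −20 °C
Reagents that add atoms: iodine, II
Why: Stork–Zhao-type olefination with the α-iodo ylide; the kinetically formed cis-oxaphosphetane places iodine cis to the alkyl chain, which gives the Z-iodoalkene holding C9–C12 and the C12 methyl group.

Step 11
Reactants: 8 (4S)-4-(2-iodoethyl)-5,5-dimethyloxolan-2-one; 14 (Z)-iodoalkene
Product: 16 (4R)-4-[(3Z)-6-[(tert-butyldiphenylsilyl)oxy]-3-methylhex-3-en-1-yl]-5,5-dimethyloxolan-2-one, via alkylzinc iodide 15 (not isolated)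
Conditions: 8, Zn dust (activated with BrCH2CH2Br and Me3SiCl), DMF, rt; then 14 (0.9 equiv), Pd(PPh3)4 (5 mol%), THF/DMF, 40 °C
Reagents that add atoms: none
Why: Negishi sp3–sp2 coupling; zinc inserts into the primary C–I bond without touching the lactone, and oxidative addition, transmetalation and reductive elimination at palladium proceed with retention of alkene geometry, so C13 ends cis to C10.

Step 12
Reactants: 16 coupled lactone
Product: 17 (4R)-4-[(3Z)-6-[(tert-butyldiphenylsilyl)oxy]-3-methylhex-3-en-1-yl]-5,5-dimethyloxolan-2-ol (both anomers)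
Conditions: i-Bu2AlH (1.15 equiv), CH2Cl2, −78 °C; aqueous potassium sodium tartrate work-up
Reagents that add atoms: none
Why: Partial reduction of a γ-lactone; the aluminium hemiacetal is stable at −78 °C, so reduction stops at the lactol.

Step 13
Reactants: 18 4-chloro-1,1-dimethoxybutane; 19 1-phenyl-1H-tetrazole-5-thiol
Product: 20 5-[(4,4-dimethoxybutyl)sulfanyl]-1-phenyl-1H-tetrazole
Conditions: K2CO3 (1.5 equiv), NaI (10 mol%), DMF, 60 °C
Reagents that add atoms: none
Why: SN2 alkylation of the soft thiolate with iodide catalysis; the acetal is inert to base.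

Step 14
Reactants: 20 sulfide
Product: 21 5-[(4,4-dimethoxybutyl)sulfonyl]-1-phenyl-1H-tetrazole
Conditions: (NH4)6Mo7O24·4H2O (10 mol%), 30% H2O2 (5 equiv), MeOH, 0 °C to rt
Reagents that add atoms: hydrogen peroxide, OO
Why: Molybdate-catalysed oxidation of sulfide to sulfone; methanol as solvent keeps any acetal exchange degenerate.

Step 15
Reactants: 17 lactol; 21 sulfone
Product: 22 (3R,5E)-3-[(3Z)-6-[(tert-butyldiphenylsilyl)oxy]-3-methylhex-3-en-1-yl]-9,9-dimethoxy-2-methylnon-5-en-2-ol
Conditions: KN(SiMe3)2 (2.3 equiv) added to 17 and 21 (1.4 equiv), DME, −60 °C to rt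
Reagents that add atoms: none
Why: Julia–Kocienski olefination; the first equivalent of base opens the lactol to the alkoxide aldehyde, and the metalated phenyltetrazolyl sulfone adds to it, followed by Smiles rearrangement and anti elimination. With potassium in DME the anti adduct dominates, which gives the E-C3=C4 alkene and frees the tertiary C15 hydroxyl.

Step 16
Reactants: 22 E-alkenol
Product: 23 methyl (2S)-2-[(2R,4R)-4-[(3Z)-6-[(tert-butyldiphenylsilyl)oxy]-3-methylhex-3-en-1-yl]-5,5-dimethyloxolan-2-yl]-5,5-dimethoxypentanoate
Conditions: PdCl2 (10 mol%), CuCl2 (3 equiv), NaOAc (3 equiv), CO (1 atm), MeOH, rt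
Reagents that add atoms: carbon monoxide, [C-]#[O+]; methanol, CO
Why: Wacker-type intramolecular alkoxycarbonylation: the C15 hydroxyl attacks C3 of the palladium-bound alkene anti to the metal (5-exo), CO inserts into the C4–Pd bond with retention and methanol releases the ester, while CuCl2 reoxidises zerovalent palladium. Anti addition across the E-alkene fixes C4 relative to C3, and the cis C1/C3 ring should be favoured because both arms sit pseudo-equatorial, away from the axial C15 methyl group.

Step 17
Reactants: 23 silyl ether ester
Product: 24 methyl (2S)-2-[(2R,4R)-4-[(3Z)-6-hydroxy-3-methylhex-3-en-1-yl]-5,5-dimethyloxolan-2-yl]-5,5-dimethoxypentanoate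
Conditions: Bu4NF (1.5 equiv), AcOH (1.5 equiv), THF, 0 °C to rt
Reagents that add atoms: none
Why: Fluoride cleavage of the silyl ether; buffering with acetic acid keeps the medium from enolising the β-alkoxy ester at C4.

Step 18
Reactants: 24 alcohol
Product: 25 methyl (2S)-2-[(2R,4R)-4-[(3Z)-6-iodo-3-methylhex-3-en-1-yl]-5,5-dimethyloxolan-2-yl]-5,5-dimethoxypentanoate
Conditions: PPh3 (1.3 equiv), I2 (1.3 equiv), imidazole (2 equiv), CH2Cl2, 0 °C
Reagents that add atoms: iodine, II
Why: Appel-type iodination of the primary C9 alcohol; imidazole keeps the medium neutral for the acetal.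

Step 19
Reactants: 25 iodide; 26 triethyl phosphonoacetate
Product: 27 ethyl (5Z)-2-(diethoxyphosphoryl)-6-methyl-8-[(3R,5R)-2,2-dimethyl-5-[(2S)-1,5,5-trimethoxy-1-oxopentan-2-yl]oxolan-3-yl]oct-5-enoate (both epimers at the phosphonate carbon C8)
Conditions: 26 (3 equiv), NaH (2.8 equiv), DMF, 0 °C; then 25, 55 °C
Reagents that add atoms: none
Why: SN2 alkylation of the stabilised phosphonoacetate anion by a primary iodide forms C8–C9. The anion is used in excess over NaH so that no free hydride can enolise the C4 ester, and the excess limits dialkylation; the C8 centre is lost again in step 21.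

Step 20
Reactants: 27 phosphonate acetal
Product: 28 ethyl (5Z)-2-(diethoxyphosphoryl)-8-[(3R,5R)-5-[(2S)-1-methoxy-1,5-dioxopentan-2-yl]-2,2-dimethyloxolan-3-yl]-6-methyloct-5-enoate (both C8 epimers)
Conditions: PPTS (20 mol%), acetone/H2O (10:1), 45 °C
Reagents that add atoms: water, O
Why: Mild acid hydrolysis of the dimethyl acetal frees the C7 aldehyde; esters, the oxolane and the trisubstituted alkene tolerate pyridinium acid.

Step 21
Reactants: 28 phosphonate aldehyde
Product: 29 8-ethyl 12-methyl (1R,4Z,8E,12S,13R)-4,15,15-trimethyl-14-oxabicyclo[11.2.1]hexadeca-4,8-diene-8,12-dicarboxylate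
Conditions: LiCl (10 equiv), DBU (5 equiv), MeCN, 28 added by syringe pump to 1 mM final concentration, rt
Reagents that add atoms: none
Why: Intramolecular Horner–Wadsworth–Emmons olefination under Masamune–Roush conditions closes the 14-membered ring at C7=C8. The α-alkyl phosphonoacetate gives the enoate with the ester trans to C6 (E), and the amidine base with lithium chelation is too weak to epimerise C4.

Step 22
Reactants: 29 macrocyclic diester
Product: 30 [(1R,4Z,8E,12R,13R)-4,15,15-trimethyl-14-oxabicyclo[11.2.1]hexadeca-4,8-diene-8,12-diyl]dimethanol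
Conditions: i-Bu2AlH (6 equiv), CH2Cl2, −78 to −20 °C; aqueous potassium sodium tartrate work-up
Reagents that add atoms: none
Why: Hydride reduction of both esters; the enoate is reduced 1,2 to the allylic alcohol and the C18 ester to the primary alcohol, which also removes the epimerisable ester from C4.

Step 23
Reactants: 30 diol
Product: 31 (1R,4Z,8E,12R,13R)-12-(hydroxymethyl)-4,15,15-trimethyl-14-oxabicyclo[11.2.1]hexadeca-4,8-diene-8-carbaldehyde
Conditions: activated MnO2 (20 equiv), CH2Cl2, rt
Reagents that add atoms: none
Why: MnO2 oxidises allylic alcohols selectively, so only the alcohol on C8 becomes the aldehyde and the C18 alcohol stays free; the neutral medium gives no catalyst for oxa-Michael addition of that alcohol to C7.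

Step 24
Reactants: 31 hydroxy enal; 32 allyl hydrogen malonate, 3-oxo-3-(prop-2-en-1-yloxy)propanoic acid
Product: 33 [(1R,4Z,8E,12R,13R)-8-formyl-4,15,15-trimethyl-14-oxabicyclo[11.2.1]hexadeca-4,8-dien-12-yl]methyl prop-2-en-1-yl propanedioate
Conditions: 32 (1.5 equiv), DCC (1.5 equiv), DMAP (10 mol%), CH2Cl2, 0 °C
Reagents that add atoms: none
Why: Carbodiimide esterification of the single free primary alcohol; malonic half esters couple readily at 0 °C, and the enal is inert to these conditions.

Step 25
Reactants: 33 allyl malonate
Product: 34 target, 3-{[(1R,4Z,8E,12R,13R)-8-formyl-4,15,15-trimethyl-14-oxabicyclo[11.2.1]hexadeca-4,8-dien-12-yl]methoxy}-3-oxopropanoic acid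
Conditions: Pd(PPh3)4 (5 mol%), sodium p-toluenesulfinate (1.5 equiv), THF/MeOH, rt; then dilute HCl to pH 3, cold work-up
Reagents that add atoms: none
Why: Zerovalent palladium ionises the allyl ester to an allylpalladium carboxylate and the sulfinate traps the allyl group (Tsuji–Trost deallylation); the conditions are neutral, free of amine and at room temperature, which suits the enal and the heat-sensitive malonic half ester.

## Compound list

1 | (+)-α-pinene, (1R,5R)-2,6,6-trimethylbicyclo[3.1.1]hept-2-ene | CC1=CC[C@@H]2C[C@H]1C2(C)C | starting material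
2 | cis-pinonic acid, 2-[(1S,3S)-3-acetyl-2,2-dimethylcyclobutyl]acetic acid | OC(=O)C[C@@H]1C[C@H](C(C)=O)C1(C)C | intermediate
3 | 2-[(1S,3S)-3-acetoxy-2,2-dimethylcyclobutyl]acetic acid | OC(=O)C[C@@H]1C[C@H](OC(C)=O)C1(C)C | intermediate
4 | 2-[(1S,3S)-3-hydroxy-2,2-dimethylcyclobutyl]acetic acid | OC(=O)C[C@@H]1C[C@H](O)C1(C)C | intermediate
5 | (S)-2-(2,2-dimethyl-3-oxocyclobutyl)acetic acid | O=C1C[C@@H](CC(=O)O)C1(C)C | intermediate
6 | (R)-terpenylic acid, 2-[(3R)-2,2-dimethyl-5-oxooxolan-3-yl]acetic acid | O=C1C[C@@H](CC(=O)O)C(C)(C)O1 | intermediate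
7 | (4R)-4-(2-hydroxyethyl)-5,5-dimethyloxolan-2-one | O=C1C[C@@H](CCO)C(C)(C)O1 | intermediate
8 | (4S)-4-(2-iodoethyl)-5,5-dimethyloxolan-2-one | O=C1C[C@@H](CCI)C(C)(C)O1 | intermediate
9 | propane-1,3-diol | OCCCO | starting material
10 | 3-[(tert-butyldiphenylsilyl)oxy]propan-1-ol | OCCCO[Si](c1ccccc1)(c1ccccc1)C(C)(C)C | intermediate
11 | 3-[(tert-butyldiphenylsilyl)oxy]propanal | O=CCCO[Si](c1ccccc1)(c1ccccc1)C(C)(C)C | intermediate
12 | ethyltriphenylphosphonium iodide | CC[P+](c1ccccc1)(c1ccccc1)c1ccccc1.[I-] | starting material
13 | (1-iodoethyl)triphenylphosphonium iodide | CC(I)[P+](c1ccccc1)(c1ccccc1)c1ccccc1.[I-] | intermediate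
14 | (Z)-tert-butyl[(4-iodopent-3-en-1-yl)oxy]diphenylsilane | C/C(I)=C/CCO[Si](c1ccccc1)(c1ccccc1)C(C)(C)C | intermediate
15 | {2-[(3S)-2,2-dimethyl-5-oxooxolan-3-yl]ethyl}(iodo)zinc | O=C1C[C@@H](CC[Zn]I)C(C)(C)O1 | intermediate
16 | (4R)-4-[(3Z)-6-[(tert-butyldiphenylsilyl)oxy]-3-methylhex-3-en-1-yl]-5,5-dimethyloxolan-2-one | O=C1C[C@@H](CC/C(C)=C\CCO[Si](c2ccccc2)(c2ccccc2)C(C)(C)C)C(C)(C)O1 | intermediate
17 | (4R)-4-[(3Z)-6-[(tert-butyldiphenylsilyl)oxy]-3-methylhex-3-en-1-yl]-5,5-dimethyloxolan-2-ol (both anomers) | OC1C[C@@H](CC/C(C)=C\CCO[Si](c2ccccc2)(c2ccccc2)C(C)(C)C)C(C)(C)O1 | intermediate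
18 | 4-chloro-1,1-dimethoxybutane | COC(CCCCl)OC | starting material
19 | 1-phenyl-1H-tetrazole-5-thiol | Sc1nnnn1-c1ccccc1 | starting material
20 | 5-[(4,4-dimethoxybutyl)sulfanyl]-1-phenyl-1H-tetrazole | COC(CCCSc1nnnn1-c1ccccc1)OC | intermediate
21 | 5-[(4,4-dimethoxybutyl)sulfonyl]-1-phenyl-1H-tetrazole | COC(CCCS(=O)(=O)c1nnnn1-c1ccccc1)OC | intermediate
22 | (3R,5E)-3-[(3Z)-6-[(tert-butyldiphenylsilyl)oxy]-3-methylhex-3-en-1-yl]-9,9-dimethoxy-2-methylnon-5-en-2-ol | COC(CC/C=C/C[C@@H](CC/C(C)=C\CCO[Si](c1ccccc1)(c1ccccc1)C(C)(C)C)C(C)(C)O)OC | intermediate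
23 | methyl (2S)-2-[(2R,4R)-4-[(3Z)-6-[(tert-butyldiphenylsilyl)oxy]-3-methylhex-3-en-1-yl]-5,5-dimethyloxolan-2-yl]-5,5-dimethoxypentanoate | COC(CC[C@H](C(=O)OC)[C@H]1C[C@@H](CC/C(C)=C\CCO[Si](c2ccccc2)(c2ccccc2)C(C)(C)C)C(C)(C)O1)OC | intermediate
24 | methyl (2S)-2-[(2R,4R)-4-[(3Z)-6-hydroxy-3-methylhex-3-en-1-yl]-5,5-dimethyloxolan-2-yl]-5,5-dimethoxypentanoate | COC(CC[C@H](C(=O)OC)[C@H]1C[C@@H](CC/C(C)=C\CCO)C(C)(C)O1)OC | intermediate
25 | methyl (2S)-2-[(2R,4R)-4-[(3Z)-6-iodo-3-methylhex-3-en-1-yl]-5,5-dimethyloxolan-2-yl]-5,5-dimethoxypentanoate | COC(CC[C@H](C(=O)OC)[C@H]1C[C@@H](CC/C(C)=C\CCI)C(C)(C)O1)OC | intermediate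
26 | triethyl phosphonoacetate | CCOC(=O)CP(=O)(OCC)OCC | starting material
27 | ethyl (5Z)-2-(diethoxyphosphoryl)-6-methyl-8-[(3R,5R)-2,2-dimethyl-5-[(2S)-1,5,5-trimethoxy-1-oxopentan-2-yl]oxolan-3-yl]oct-5-enoate (both C8 epimers) | COC(CC[C@H](C(=O)OC)[C@H]1C[C@@H](CC/C(C)=C\CCC(C(=O)OCC)P(=O)(OCC)OCC)C(C)(C)O1)OC | intermediate
28 | ethyl (5Z)-2-(diethoxyphosphoryl)-8-[(3R,5R)-5-[(2S)-1-methoxy-1,5-dioxopentan-2-yl]-2,2-dimethyloxolan-3-yl]-6-methyloct-5-enoate (both C8 epimers) | O=CCC[C@H](C(=O)OC)[C@H]1C[C@@H](CC/C(C)=C\CCC(C(=O)OCC)P(=O)(OCC)OCC)C(C)(C)O1 | intermediate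
29 | 8-ethyl 12-methyl (1R,4Z,8E,12S,13R)-4,15,15-trimethyl-14-oxabicyclo[11.2.1]hexadeca-4,8-diene-8,12-dicarboxylate | C/C1=C/CC/C(C(=O)OCC)=C\CC[C@H](C(=O)OC)[C@H]2C[C@@H](CC1)C(C)(C)O2 | intermediate
30 | [(1R,4Z,8E,12R,13R)-4,15,15-trimethyl-14-oxabicyclo[11.2.1]hexadeca-4,8-diene-8,12-diyl]dimethanol | C/C1=C/CC/C(CO)=C\CC[C@H](CO)[C@H]2C[C@@H](CC1)C(C)(C)O2 | intermediate
31 | (1R,4Z,8E,12R,13R)-12-(hydroxymethyl)-4,15,15-trimethyl-14-oxabicyclo[11.2.1]hexadeca-4,8-diene-8-carbaldehyde | C/C1=C/CC/C(C=O)=C\CC[C@H](CO)[C@H]2C[C@@H](CC1)C(C)(C)O2 | intermediate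
32 | allyl hydrogen malonate, 3-oxo-3-(prop-2-en-1-yloxy)propanoic acid | C=CCOC(=O)CC(=O)O | starting material
33 | [(1R,4Z,8E,12R,13R)-8-formyl-4,15,15-trimethyl-14-oxabicyclo[11.2.1]hexadeca-4,8-dien-12-yl]methyl prop-2-en-1-yl propanedioate | C/C1=C/CC/C(C=O)=C\CC[C@H](COC(=O)CC(=O)OCC=C)[C@H]2C[C@@H](CC1)C(C)(C)O2 | intermediate
34 | 3-{[(1R,4Z,8E,12R,13R)-8-formyl-4,15,15-trimethyl-14-oxabicyclo[11.2.1]hexadeca-4,8-dien-12-yl]methoxy}-3-oxopropanoic acid (CNP0170412.1) | C/C1=C/CC/C(C=O)=C\CC[C@H](COC(=O)CC(=O)O)[C@H]2C[C@@H](CC1)C(C)(C)O2 | target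

## Step count and least certain steps

Total step count: 25. Longest linear sequence: 20 steps (steps 1–7, 11, 12 and 15–25); steps 8–10 and 13–14 make the two side fragments.

**Step 5 (key step).** The most likely losses are incomplete recovery of a small, water-soluble acid when it is separated from m-chlorobenzoic acid, and, less likely, leakage to migration of the C2 methylene.
Fallback: it sets out from 5 and comes back at 6. Irradiation of 5 in methanol (Pyrex filter, about 300 nm) cleaves the more substituted C3–C15 bond, and the acyl–alkyl biradical recloses on oxygen to an oxacarbene that methanol traps. This photochemical ring expansion of a cyclobutanone gives 2-[(3S)-5-methoxy-2,2-dimethyloxolan-3-yl]acetic acid F1. Oxidation with CrO3 and H2SO4 in acetone then hydrolyses the acetal and oxidises the lactol to 6.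

**Step 15.** The gem-dimethyl lactolate may open too slowly, so that the metalated sulfone self-condenses before it meets the aldehyde; E/Z selectivity may also erode, and each geometric isomer would become a C4 epimer in step 16.
Fallback: it sets out from 17 and comes back at 22, and it replaces olefination by alkyne hydrometalation and cross-coupling.
- Ohira–Bestmann homologation (dimethyl (1-diazo-2-oxopropyl)phosphonate, K2CO3, MeOH) gives (3R)-3-[(3Z)-6-[(tert-butyldiphenylsilyl)oxy]-3-methylhex-3-en-1-yl]-2-methylhex-5-yn-2-ol F2.
- Syn hydrozirconation with Cp2Zr(H)Cl and iodinolysis gives the geometrically pure (3R,5E)-3-[(3Z)-6-[(tert-butyldiphenylsilyl)oxy]-3-methylhex-3-en-1-yl]-6-iodo-2-methylhex-5-en-2-ol F3.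
- Hydroboration of 3,3-dimethoxyprop-1-ene with 9-BBN gives 9-(3,3-dimethoxypropyl)-9-borabicyclo[3.3.1]nonane F4.
- B-alkyl Suzuki coupling of F3 and F4 (PdCl2(dppf), AsPh3, Cs2CO3, DMF/THF/H2O) gives 22.

**Step 16.** The facial selectivity of the oxypalladation may be poor (cis against trans oxolane, decided only by a kinetic preference), and β-hydride elimination from the secondary alkylpalladium at C4 may compete with CO insertion.
Fallback: it sets out from 22 and comes back at 23, and it separates ring closure from C–C bond formation. Hg(OCOCF3)2 in MeCN at 0 °C, then aqueous NaCl, gives chloro{(1S)-1-[(2R,4R)-4-[(3Z)-6-[(tert-butyldiphenylsilyl)oxy]-3-methylhex-3-en-1-yl]-5,5-dimethyloxolan-2-yl]-4,4-dimethoxybutyl}mercury F5. The oxymercuration is anti and reversible, so the ring closure can equilibrate toward the cis isomer. The alkylmercurial does not β-eliminate, so the trans isomer can be removed before the next step. Li2PdCl4 under CO (5–10 atm) in MeOH then exchanges mercury for palladium and carbonylates with retention to give 23. This fallback does not remove the underlying uncertainty about the size of the cis preference; it only allows equilibration and separation.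

**Step 21.** Intermolecular olefination (oligomers) may compete with ring closure, and ring strain may erode the E preference.
Fallback: it sets out from 27 and comes back at 29, and it closes the ring by metathesis.
- Aqueous formaldehyde and K2CO3 convert the phosphonate into ethyl (5Z)-6-methyl-2-methylidene-8-[(3R,5R)-2,2-dimethyl-5-[(2S)-1,5,5-trimethoxy-1-oxopentan-2-yl]oxolan-3-yl]oct-5-enoate F6.
- PPTS in wet acetone gives ethyl (5Z)-8-[(3R,5R)-5-[(2S)-1-methoxy-1,5-dioxopentan-2-yl]-2,2-dimethyloxolan-3-yl]-6-methyl-2-methylideneoct-5-enoate F7.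
- Non-basic methylenation (Zn, CH2Br2, TiCl4) gives ethyl (5Z)-8-[(3R,5R)-5-[(2S)-1-methoxy-1-oxohex-5-en-2-yl]-2,2-dimethyloxolan-3-yl]-6-methyl-2-methylideneoct-5-enoate F8.
- Ring-closing metathesis with second-generation Hoveyda–Grubbs catalyst (toluene, 80 °C, 1 mM) releases ethene and gives 29.

**Step 25.** The allylpalladium intermediate may allylate the malonate methylene instead of the sulfinate, and the sulfinate or the liberated carboxylate may add to the enal.
Fallback: it sets out from 31 and comes back at 34. Heating 31 with Meldrum's acid in toluene at about 85 °C opens the dioxanedione at the C18 hydroxyl with loss of acetone and gives the half ester directly. It makes no new compound (F0); its own risk is condensation of Meldrum's acid with the enal.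

## Further compounds

F1 | step 5 | 2-[(3S)-5-methoxy-2,2-dimethyloxolan-3-yl]acetic acid (both anomers) | COC1C[C@@H](CC(=O)O)C(C)(C)O1
F2 | step 15 | (3R)-3-[(3Z)-6-[(tert-butyldiphenylsilyl)oxy]-3-methylhex-3-en-1-yl]-2-methylhex-5-yn-2-ol | C#CC[C@@H](CC/C(C)=C\CCO[Si](c1ccccc1)(c1ccccc1)C(C)(C)C)C(C)(C)O
F3 | step 15 | (3R,5E)-3-[(3Z)-6-[(tert-butyldiphenylsilyl)oxy]-3-methylhex-3-en-1-yl]-6-iodo-2-methylhex-5-en-2-ol | I/C=C/C[C@@H](CC/C(C)=C\CCO[Si](c1ccccc1)(c1ccccc1)C(C)(C)C)C(C)(C)O
F4 | step 15 | 9-(3,3-dimethoxypropyl)-9-borabicyclo[3.3.1]nonane | COC(CCB1C2CCCC1CCC2)OC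
F5 | step 16 | chloro{(1S)-1-[(2R,4R)-4-[(3Z)-6-[(tert-butyldiphenylsilyl)oxy]-3-methylhex-3-en-1-yl]-5,5-dimethyloxolan-2-yl]-4,4-dimethoxybutyl}mercury | COC(CC[C@H]([Hg]Cl)[C@H]1C[C@@H](CC/C(C)=C\CCO[Si](c2ccccc2)(c2ccccc2)C(C)(C)C)C(C)(C)O1)OC
F6 | step 21 | ethyl (5Z)-6-methyl-2-methylidene-8-[(3R,5R)-2,2-dimethyl-5-[(2S)-1,5,5-trimethoxy-1-oxopentan-2-yl]oxolan-3-yl]oct-5-enoate | COC(CC[C@H](C(=O)OC)[C@H]1C[C@@H](CC/C(C)=C\CCC(=C)C(=O)OCC)C(C)(C)O1)OC
F7 | step 21 | ethyl (5Z)-8-[(3R,5R)-5-[(2S)-1-methoxy-1,5-dioxopentan-2-yl]-2,2-dimethyloxolan-3-yl]-6-methyl-2-methylideneoct-5-enoate | O=CCC[C@H](C(=O)OC)[C@H]1C[C@@H](CC/C(C)=C\CCC(=C)C(=O)OCC)C(C)(C)O1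
F8 | step 21 | ethyl (5Z)-8-[(3R,5R)-5-[(2S)-1-methoxy-1-oxohex-5-en-2-yl]-2,2-dimethyloxolan-3-yl]-6-methyl-2-methylideneoct-5-enoate | C=CCC[C@H](C(=O)OC)[C@H]1C[C@@H](CC/C(C)=C\CCC(=C)C(=O)OCC)C(C)(C)O1
F0 | step 25 | none | none
A1 | alternative 1 | 14-membered syn homoallylic alcohol with a Z-(methoxymethoxy)ethenyl group on C4, C15 triethylsilyl ether and a silyloxymethyl group on C8 | C/C1=C/CC/C(CO[Si](C)(C)C(C)(C)C)=C\CC[C@H](/C=C\OCOC)[C@H](O)C[C@@H](CC1)C(C)(C)O[Si](CC)(CC)CC
A2 | alternative 2 | cis-3-formyl-2,2-dimethyloxolane carrying the silyl-protected C4–C7 arm on C3 | CC(C)(C)[Si](C)(C)OCCC[C@H](CO[Si](C(C)C)(C(C)C)C(C)C)[C@H]1C[C@@H](C=O)C(C)(C)O1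
A3 | alternative 3 | 3,5-cis-oxolane with the C18 methyl ester on C4, a p-methoxybenzyl ether on C7 and a silyl ether on C9 | COc1ccc(COCCC[C@H](C(=O)OC)[C@H]2C[C@@H](CC/C(C)=C\CCO[Si](c3ccccc3)(c3ccccc3)C(C)(C)C)C(C)(C)O2)cc1
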